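Everything rests on cutting the tertiary C3–O aryl ether bond of ring A back to an exocyclic C3 methylene and a phenol. A Co(salen)-catalysed hydrogen-atom-transfer/radical–polar crossover hydroetherification forms that C–O bond and the C–H bond of the C3 methyl in one operation and sets C3. It exploits that C3 bears only a methyl and the ether oxygen, lies between the CH2 groups C2 and C4, and needs the oxygen axial (α) with the methyl equatorial, while the oxygen sits ortho to the biaryl bond and para to an allyl group. The precursor is a trans-fused 10β-methyl decalin with a 7β-hydroxyisopropyl group and a C3 exo-methylene, paired with 4-bromo-2-iodophenol; both cross-couplings follow.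

Key step: step 6

Remark: decalin positions carry eudesmane-type numbers (ring A: C1–C5 and C10; ring B: C5–C10; angular methyl on C10; side chain C11 on C7) and α is the face opposite the C10 methyl. Commercial (+)-dihydrocarvone may contain its C2 epimer, which is harmless because C2 becomes trigonal in step 1.

Step 1
Reactants: 1 (2R,5R)-(+)-dihydrocarvone; 2 methyl vinyl ketone
Product: 5 diketone (2S,5R)-2-methyl-2-(3-oxobutyl)-5-(prop-1-en-2-yl)cyclohexan-1-one, via imine 3 (not isolated), via Michael-adduct imine 4 (not isolated)
Conditions: (R)-1-phenylethylamine, TsOH (cat.), toluene, reflux (Dean–Stark); then 2, 40 °C; then aq. AcOH, rt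
Reagents that add atoms: water, O (ring-carbonyl oxygen restored on hydrolysis); (R)-1-phenylethylamine, C[C@@H](N)c1ccccc1 (its nitrogen and phenylethyl group are present only in 3 and 4)
Why: Chiral-imine Michael addition, in which the more substituted secondary enamine tautomer of imine 3 adds to 2 at the methyl-bearing carbon through a compact aza-ene-like transition state, the (R)-phenylethyl group steering the new C–C bond to the ring face anti to the isopropenyl group so that the quaternary centre (future C10) carries its methyl cis to that group, after which aqueous acetic acid hydrolyses imine 4 to the 1,5-diketone.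

Step 2
Reactants: 5 diketone
Product: 7 octalenone (4aS,7R)-4a-methyl-7-(prop-1-en-2-yl)-4,4a,5,6,7,8-hexahydronaphthalen-2(3H)-one, via aldol ketol 6 (not isolated)
Conditions: NaOMe, MeOH, 60 °C
Reagents that add atoms: none
Why: Intramolecular aldol condensation (the ring-closing half of a Robinson annulation), in which the methyl ketone enolate adds to the ring carbonyl to close six-membered ring A and ketol 6 dehydrates to the conjugated enone, neither stereocentre being enolisable.

Step 3
Reactants: 7 octalenone
Product: 8 trans-decalone (4aS,7R,8aS)-4a-methyl-7-(prop-1-en-2-yl)octahydronaphthalen-2(1H)-one (5α-H, 10β-methyl, 7β-isopropenyl)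
Conditions: Li, NH3(l)/THF, t-BuOH (1 equiv), −78 °C; then NH4Cl
Reagents that add atoms: none
Why: Dissolving-metal (Birch-type) enone reduction, in which the C5 carbanion is protonated axially, anti to the angular C10 methyl, to give the trans ring fusion, while the lithium enolate shields the carbonyl and the isolated isopropenyl alkene is not reduced.

Step 4
Reactants: 8 trans-decalone
Product: 9 hydroxy ketone (4aS,7R,8aS)-7-(2-hydroxypropan-2-yl)-4a-methyloctahydronaphthalen-2(1H)-one
Conditions: Co(acac)2 (cat.), PhSiH3, O2 (1 atm), THF, rt
Reagents that add atoms: dioxygen, O=O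
Why: Mukaiyama hydration, in which cobalt-hydride hydrogen-atom transfer to the 1,1-disubstituted alkene and capture of the tertiary radical by O2 give the Markovnikov tertiary alcohol at C11 (no new stereocentre), the ketone being inert to the silane under these conditions.

Step 5
Reactants: 9 hydroxy ketone
Product: 10 exo-methylene alcohol 2-[(2R,4aS,8aS)-4a-methyl-7-methylidenedecahydronaphthalen-2-yl]propan-2-ol
Conditions: Ph3PCH3Br, KOtBu (excess ylide), THF, 0 °C to rt
Reagents that add atoms: methylenetriphenylphosphorane, C=P(c1ccccc1)(c1ccccc1)c1ccccc1 (from methyltriphenylphosphonium bromide, C[P+](c1ccccc1)(c1ccccc1)c1ccccc1.[Br-])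
Why: Wittig methylenation of the unhindered C3 ketone with excess ylide, the tertiary alcohol being at most reversibly deprotonated and C5 lying β to the carbonyl, so that no stereocentre is at risk.

Step 6
Reactants: 10 exo-methylene alcohol; 11 4-bromo-2-iodophenol
Product: 12 tertiary aryl ether 2-[(2R,4aS,7R,8aS)-7-(4-bromo-2-iodophenoxy)-4a,7-dimethyldecahydronaphthalen-2-yl]propan-2-ol (3α-aryloxy axial, 3β-methyl equatorial)
Conditions: Co(salen) complex N,N'-bis(3,5-di-tert-butylsalicylidene)-1,2-cyclohexanediaminocobalt (divalent cobalt, 5 mol %), N-fluoro-2,4,6-trimethylpyridinium tetrafluoroborate (2 equiv), (Me2SiH)2O (1 equiv), 11 (3 equiv), PhCF3, 0 °C to rt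
Reagents that add atoms: none
Why: A trivalent cobalt hydride, formed from the Co(salen) complex, the N-fluoropyridinium oxidant and the silane, transfers a hydrogen atom to the exocyclic CH2 of 10 (Markovnikov MHAT), and the tertiary C3 radical is captured by cobalt and oxidised to a tetravalent alkylcobalt/tertiary cation equivalent that the phenol oxygen of 11 attacks (radical–polar crossover). The closest known reaction is the Co(salen)/silane/N-fluoropyridinium Markovnikov hydroalkoxylation of 1,1-disubstituted alkenes, which accepts phenols as nucleophiles on simpler alkenes. No ring closes; the only bonds formed are C3–O and the C–H of the new C3 methyl. The new C3 stereocentre is controlled by the trans-decalin chair: the bulky cobalt residue should sit on the equatorial β side and be displaced with inversion, and a free cation is likewise attacked along the axial α trajectory, which meets only the axial hydrogens on C1 and C5 and avoids torsional strain with the C–H bonds on C2 and C4, so the oxygen should end up axial (3α) with the methyl equatorial, which is also the more stable arrangement; this facial preference is expected but unproven here, and any 3β epimer would be removed by chromatography. The step needs chemoselectivity for one alkene and for the phenol over the C11 alcohol, which the substrate secures because the exo-methylene is its only C=C, C3 is flanked by CH2 groups so the cation has no better site to migrate to and any endocyclic alkene formed by isomerisation returns the same C3 radical, the C11 hydroxyl is hindered and the phenol is in excess, and the aryl C–I and C–Br bonds are inert to the cobalt hydride.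

Step 7
Reactants: 13 4-bromophenol; 14 allyl bromide
Product: 15 allyl 4-bromophenyl ether
Conditions: K2CO3, acetone, reflux
Reagents that add atoms: none
Why: Williamson ether synthesis of a phenoxide with a reactive allylic bromide under mild carbonate conditions.

Step 8
Reactants: 15 allyl 4-bromophenyl ether
Product: 17 2-allyl-4-bromophenol, via ortho-dienone 16 (not isolated)
Conditions: N,N-diethylaniline, 200 °C
Reagents that add atoms: none
Why: Thermal aromatic Claisen rearrangement, a [3,3]-sigmatropic shift to the free ortho position followed by tautomerisation of dienone 16 to the phenol, the para position being blocked by bromine.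

Step 9
Reactants: 17 2-allyl-4-bromophenol
Product: 18 2-allyl-4-(4,4,5,5-tetramethyl-1,3,2-dioxaborolan-2-yl)phenol
Conditions: B2pin2, Pd(dppf)Cl2 (cat.), KOAc, 1,4-dioxane, 85 °C
Reagents that add atoms: bis(pinacolato)diboron, CC1(C)OB(OC1(C)C)B1OC(C)(C)C(C)(C)O1
Why: Miyaura borylation of the aryl bromide, in which the weak base KOAc leaves the phenol protonated and should not promote migration of the allyl double bond.

Step 10
Reactants: 12 tertiary aryl ether; 18 arylboronate
Product: 19 bromo biaryl ether 2-allyl-4-[5-bromo-2-({(2R,4aS,7R,8aS)-7-(2-hydroxypropan-2-yl)-2,4a-dimethyldecahydronaphthalen-2-yl}oxy)phenyl]phenol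
Conditions: Pd(PPh3)4 (cat.), K2CO3, 18 (1.05 equiv), 1,4-dioxane/H2O, 70 °C
Reagents that add atoms: none
Why: Suzuki–Miyaura coupling in which zerovalent palladium inserts into the C–I bond much faster than into the C–Br bond, so that with only a slight excess of boronate the biaryl bond ortho to the ether oxygen should form alone, the phenol travelling as its phenoxide and the tertiary ether and alcohol being inert to aqueous carbonate.

Step 11
Reactants: 19 bromo biaryl ether; 20 allylboronic acid pinacol ester
Product: 21 target 2-allyl-4-[5-allyl-2-({(2R,4aS,7R,8aS)-7-(2-hydroxypropan-2-yl)-2,4a-dimethyldecahydronaphthalen-2-yl}oxy)phenyl]phenol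
Conditions: Pd(PPh3)4 (cat.), CsF, 20 (excess), THF, reflux
Reagents that add atoms: none
Why: Suzuki–Miyaura-type sp2–sp3 coupling of the remaining aryl bromide with the fluoride-activated allylboronate, which places the allyl group para to the ether oxygen, the reaction being stopped at full conversion to limit migration of the allyl double bonds into conjugation.

Compound list
1 | (2R,5R)-(+)-dihydrocarvone, (2R,5R)-2-methyl-5-(prop-1-en-2-yl)cyclohexan-1-one | C[C@@H]1CC[C@@H](C(C)=C)CC1=O | starting material
2 | methyl vinyl ketone (but-3-en-2-one) | C=CC(C)=O | starting material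
3 | N-[(1R)-1-phenylethyl] imine of 1 (C2 epimers, in equilibrium with the secondary enamine) | CC1CC[C@@H](C(C)=C)CC1=N[C@H](C)c1ccccc1 | intermediate (not isolated)
4 | N-[(1R)-1-phenylethyl] ring imine of diketone 5 | CC(=O)CC[C@]1(C)CC[C@@H](C(C)=C)CC1=N[C@H](C)c1ccccc1 | intermediate (not isolated)
5 | (2S,5R)-2-methyl-2-(3-oxobutyl)-5-(prop-1-en-2-yl)cyclohexan-1-one | CC(=O)CC[C@]1(C)CC[C@@H](C(C)=C)CC1=O | intermediate
6 | aldol ketol, 8a-hydroxy-4a-methyl-7-(prop-1-en-2-yl)octahydronaphthalen-2(1H)-one (hydroxyl configuration at C5 not defined) | O=C1CC[C@]2(C)CC[C@@H](C(C)=C)CC2(O)C1 | intermediate (not isolated)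
7 | (4aS,7R)-4a-methyl-7-(prop-1-en-2-yl)-4,4a,5,6,7,8-hexahydronaphthalen-2(3H)-one | O=C1CC[C@]2(C)CC[C@@H](C(C)=C)CC2=C1 | intermediate
8 | (4aS,7R,8aS)-4a-methyl-7-(prop-1-en-2-yl)octahydronaphthalen-2(1H)-one (trans-fused) | O=C1CC[C@]2(C)CC[C@@H](C(C)=C)C[C@H]2C1 | intermediate
9 | (4aS,7R,8aS)-7-(2-hydroxypropan-2-yl)-4a-methyloctahydronaphthalen-2(1H)-one | O=C1CC[C@]2(C)CC[C@@H](C(C)(C)O)C[C@H]2C1 | intermediate
10 | 2-[(2R,4aS,8aS)-4a-methyl-7-methylidenedecahydronaphthalen-2-yl]propan-2-ol | C=C1CC[C@]2(C)CC[C@@H](C(C)(C)O)C[C@H]2C1 | intermediate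
11 | 4-bromo-2-iodophenol | Oc1ccc(Br)cc1I | starting material
12 | 2-[(2R,4aS,7R,8aS)-7-(4-bromo-2-iodophenoxy)-4a,7-dimethyldecahydronaphthalen-2-yl]propan-2-ol | Brc1ccc(O[C@]2(C)CC[C@]3(C)CC[C@@H](C(C)(C)O)C[C@H]3C2)c(I)c1 | intermediate
13 | 4-bromophenol | Oc1ccc(Br)cc1 | starting material
14 | allyl bromide | C=CCBr | starting material
15 | allyl 4-bromophenyl ether | C=CCOc1ccc(Br)cc1 | intermediate
16 | 6-allyl-4-bromocyclohexa-2,4-dien-1-one | C=CCC1C=C(Br)C=CC1=O | intermediate (not isolated)
17 | 2-allyl-4-bromophenol | C=CCc1cc(Br)ccc1O | intermediate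
18 | 2-allyl-4-(4,4,5,5-tetramethyl-1,3,2-dioxaborolan-2-yl)phenol | C=CCc1cc(B2OC(C)(C)C(C)(C)O2)ccc1O | intermediate
19 | 2-allyl-4-[5-bromo-2-({(2R,4aS,7R,8aS)-7-(2-hydroxypropan-2-yl)-2,4a-dimethyldecahydronaphthalen-2-yl}oxy)phenyl]phenol | Brc1ccc(O[C@]2(C)CC[C@]3(C)CC[C@@H](C(C)(C)O)C[C@H]3C2)c(-c2ccc(O)c(CC=C)c2)c1 | intermediate
20 | allylboronic acid pinacol ester | C=CCB1OC(C)(C)C(C)(C)O1 | starting material
21 | 2-allyl-4-[5-allyl-2-({(2R,4aS,7R,8aS)-7-(2-hydroxypropan-2-yl)-2,4a-dimethyldecahydronaphthalen-2-yl}oxy)phenyl]phenol (CNP0342687.1) | C=CCc1ccc(O[C@]2(C)CC[C@]3(C)CC[C@@H](C(C)(C)O)C[C@H]3C2)c(-c2ccc(O)c(CC=C)c2)c1 | target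

Total step count: 11
Longest linear sequence: 8 steps (steps 1–6, 10 and 11); the boronate branch (steps 7–9) joins at step 10.

Steps most likely to fail

1. Step 6. Facial selectivity at C3 may be poor, with equatorial C–O formation competing with the axial mode. Capture of the tertiary cobalt/cation intermediate by the crowded, weakly nucleophilic ortho-iodophenol may also lose out to alkene isomerisation, elimination or hydration. The fallback uses known chemistry, sets out from ketone 8 and rejoins the route at 12. MeTi(OiPr)3 (Et2O/hexane, −30 °C to rt) should deliver methyl from the equatorial β side and give the axial tertiary alcohol (2R,4aS,7R,8aS)-2,4a-dimethyl-7-(prop-1-en-2-yl)decahydronaphthalen-2-ol F1, the minor epimer being removed by chromatography. Its potassium alkoxide (KH, THF/DMF, 0 °C to rt) displaces fluoride from 4-bromo-1-fluoro-2-nitrobenzene by SNAr to give the 4-bromo-2-nitrophenyl ether F2. Fe/NH4Cl (EtOH/H2O, 70 °C) reduces the nitro group to the aniline F3. Aprotic Sandmeyer-type iodination (tBuONO, CH2I2, MeCN, 60 °C) gives the 4-bromo-2-iodophenyl ether F4 with the isopropenyl group intact. Mukaiyama hydration as in step 4 (Co(acac)2, PhSiH3, O2, THF) then gives 12.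

2. Step 10. Oxidative addition at the iodide flanked by the tertiary ether may be slow enough that coupling at the bromide (over-arylation) and protodeboronation of the electron-rich phenol boronate compete. The fallback reverses the polarity of the two partners, sets out from 12 and rejoins at 19. The tertiary alcohol is deprotonated with MeMgCl (1 equiv, THF, −20 °C), iPrMgCl·LiCl then exchanges only the iodide, and quenching the aryl Grignard with 2-isopropoxy-4,4,5,5-tetramethyl-1,3,2-dioxaborolane gives the ortho-boronate pinacol ester F5. The partner is made from 4-iodophenol and 14 in the way 17 was made: Williamson allylation to allyl 4-iodophenyl ether F6 and thermal Claisen rearrangement to 2-allyl-4-iodophenol F7. Suzuki–Miyaura coupling of F5 with F7 (Pd(PPh3)4, K2CO3, dioxane/H2O, 60 °C) puts the oxidative addition on an unhindered iodide, which should outpace the bromide of F5, and gives 19.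

3. Step 11. Palladium-hydride-mediated migration of either allyl double bond into conjugation, or sluggish transmetalation of the allylboronate in the presence of the phenoxide, may erode the final coupling. The fallback sets out from 19 and arrives at 21 by a Stille coupling with allyltributylstannane (Pd(PPh3)4, DMF, 90 °C). This replaces the base-activated boron nucleophile with a neutral tin reagent, so no phenoxide or fluoride is present and transmetalation does not depend on boronate activation. It passes through no new compound (F0).

Further compounds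
F1 | step 6 | (2R,4aS,7R,8aS)-2,4a-dimethyl-7-(prop-1-en-2-yl)decahydronaphthalen-2-ol | O[C@]1(C)CC[C@]2(C)CC[C@@H](C(C)=C)C[C@H]2C1
F2 | step 6 | 4-bromo-2-nitrophenyl ether of F1 | O=[N+]([O-])c1cc(Br)ccc1O[C@]1(C)CC[C@]2(C)CC[C@@H](C(C)=C)C[C@H]2C1
F3 | step 6 | 2-amino-4-bromophenyl ether of F1 | Nc1cc(Br)ccc1O[C@]1(C)CC[C@]2(C)CC[C@@H](C(C)=C)C[C@H]2C1
F4 | step 6 | 4-bromo-2-iodophenyl ether of F1 | Ic1cc(Br)ccc1O[C@]1(C)CC[C@]2(C)CC[C@@H](C(C)=C)C[C@H]2C1
F5 | step 10 | 2-[(2R,4aS,7R,8aS)-7-[4-bromo-2-(4,4,5,5-tetramethyl-1,3,2-dioxaborolan-2-yl)phenoxy]-4a,7-dimethyldecahydronaphthalen-2-yl]propan-2-ol | CC1(C)OB(OC1(C)C)c1cc(Br)ccc1O[C@]1(C)CC[C@]2(C)CC[C@@H](C(C)(C)O)C[C@H]2C1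
F6 | step 10 | allyl 4-iodophenyl ether | C=CCOc1ccc(I)cc1
F7 | step 10 | 2-allyl-4-iodophenol | C=CCc1cc(I)ccc1O
F0 | step 11 | none | none
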